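The numbers belong to no real substance; the flask was simulated.

The next run hung on one comparison: how fast mono adduct takes up coupling partner against how fast starting material does.

    coupling partner + mono adduct → double product + by-product (k1 = 50.8 /M/s, Ea1 = 46.0 kJ/mol)
    coupling partner + double product → triple product + by-product (k2 = 1.49 /M/s, Ea2 = 48.0 kJ/mol)
    starting material + coupling partner → mono adduct + by-product (k3 = 19.1 /M/s, Ea3 = 50.0 kJ/mol)
    coupling partner + triple product → tetra adduct + by-product (k4 = 30.2 /M/s, Ea4 = 40.0 kJ/mol)
    double product → over-reaction product (k5 = 0.0485 /s, Ea5 = 97.0 kJ/mol)
    (constants at 50 °C)

in all of them: starting material 10 mM; coupling partner 8.00 mM; time 8.0 s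
- midnight: temperature 20 °C
- dusk: temperature 80 °C
- summer: temperature 50 °C
- dawn: temperature −10 °C

- all constants are for 50 °C and move with temperature by the activation energies

* which flask leads in amount of double product, in percent of the starting material charged ("all alike" within 1.5 percentage points) (midnight / dusk / summer / dawn / all alike)
* how much double product is there at the end, in percent of the starting material charged: midnight
* how much double product is there at the end, in percent of the starting material charged: dusk
* how much double product is there at the end, in percent of the starting material charged: summer
* how much double product is there at the end, in percent of the starting material charged: dawn

1. I looked for what stayed nearly constant. Both couplings carry [coupling partner] in their rates, so dividing one by the other removes it, and time with it. What remains is the pull ratio κ = k(mono adduct)/k(starting material), the selectivity factor, 2.66 at 50 °C.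

2. I froze κ across the flasks. The two barriers differ by 4.00 kJ/mol, far less than either barrier, while the coupling of starting material itself speeds up 340-fold from coldest to hottest.

3. With x = [starting material]/charge, integrating the ratio gave m = (x − x^κ)/(κ − 1) for [mono adduct]/charge. The over-reaction touches neither species, so it doesn't enter. Whatever had passed beyond mono adduct I called the double line: double, triple and tetra products plus over-reaction product, 1 − x − m.

4. Then I counted partner. Each starting material gone costs one, and each member of the double line at least one more. At x = 0.5, m is 20.6 %, and the bill, counting one extra per member, comes to 7.94 mM against 8.00 mM charged. So I reckoned the 8.00 mM of coupling partner, the limiting reagent, paid out with about half of the starting material left, and the double line stopping near 29.4 %.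

5. My reckoning went no further: it estimates the line and doesn't split it. But it gave the decision. On this charge I expected neither more time nor more heat to carry the line past that estimate, and the over-reaction speeds up 81000-fold over the range, far more than the coupling. I kept 50 °C and 8.0 s and chose 20 mM of coupling partner for the next run, since 20.0 mM pays for two couplings on every starting material.

6. The forecast named summer as leader, with 18 % (15 % to 21 %) there, 3.3 % at midnight, 0.1 % at dusk and 0.05 % at dawn. Its ground for summer was that "formation is well advanced and loss is still only modest".

7. Summer led with 18.1 % double product, against 3.22 % at midnight, 0.0875 % at dusk and 0.0548 % at dawn, and 4.24 % over-reaction product stood beside it in summer at 8.00 s. With 56.5 % starting material left in summer, κ of 2.66 gave mono adduct 20.8 % and a double line of 22.7 %; the four members in that flask sum to 22.7 %. The neighbour of summer charged with 20 mM reached 49.6 % double product, above the 29.4 % I had estimated for the whole double line on the smaller charge. Its 21.7 % starting material left gave, by the same κ, mono adduct 12.0 %, and that neighbour held 12.0 %.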